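## Retrosynthetic overview

1. Target 16 comes from its tris-MOM ether 15 by mild acidic removal of the three acetals (last step).
2. 15 is cut at the CH2–CH2 bond of the propanone chain into methyl ketone 7 and benzylic alcohol 12. An Ir-catalysed hydrogen-borrowing α-alkylation joins them: the alcohol's own two hydrogens end up on these two carbons, so the prenyl C=C never meets an external reductant.
3. Enabling feature: the carbonyl carbon sits on C6 of the chroman benzene ring between the oxygen-bearing C5 and C7, giving a twisted, di-ortho-shielded aryl methyl ketone that should resist self-condensation and carbonyl reduction. The other carbon of the new bond is a benzylic CH2 on C1 of the 4-hydroxy-3-prenylphenyl ring and can be carried as a primary alcohol.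
4. Ketone 7 comes from phloroacetophenone 1: 4-O-(1,1-dimethylpropargyl) ether, bis-MOM protection, propargyl Claisen/oxa-6π closure, hydrogenation. The pyran ring is the only ring built; both benzene rings are bought.
5. Alcohol 12 comes from methyl 3-bromo-4-hydroxybenzoate 8: MOM protection, Suzuki prenylation, ester reduction.

Key step: step 8

Remark: the target has no stereocentre and no stereogenic double bond, so no stereocontrol is needed; only the transient enone 14 carries a geometry descriptor (E).

## Route

Step 1
Reactants: 1 2,4,6-trihydroxyacetophenone; 2 3-chloro-3-methylbut-1-yne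
Product: 3 1-[2,6-dihydroxy-4-(2-methylbut-3-yn-2-yloxy)phenyl]ethanone
Conditions: 2 (1.2 equiv), K2CO3 (1.2 equiv), KI (cat.), CuI (cat.), acetone, 55 °C
Reagents that add atoms: none
Why: Copper-assisted Williamson-type propargylic O-alkylation should take the C4 hydroxyl, the most acidic one (para to the acetyl group), while the bulky tertiary electrophile is slow at the two ortho hydroxyls that flank the acetyl group.

Step 2
Reactants: 3 1-[2,6-dihydroxy-4-(2-methylbut-3-yn-2-yloxy)phenyl]ethanone
Product: 4 1-[2,6-bis(methoxymethoxy)-4-(2-methylbut-3-yn-2-yloxy)phenyl]ethanone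
Conditions: NaH (2.2 equiv), MOMCl (2.5 equiv), DMF, 0 °C to rt
Reagents that add atoms: chloromethyl methyl ether (MOMCl), COCCl
Why: Williamson-type O-alkylation of the two sodium phenoxides with an α-chloro ether should cap both ortho hydroxyls, which makes the later pyran closure unambiguous and supplies base-stable protection for step 8.

Step 3
Reactants: 4 1-[2,6-bis(methoxymethoxy)-4-(2-methylbut-3-yn-2-yloxy)phenyl]ethanone
Product: 6 1-[5,7-bis(methoxymethoxy)-2,2-dimethyl-2H-chromen-6-yl]ethanone, via ortho-allenylphenol 5 (not isolated)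
Conditions: o-xylene, 140 °C
Reagents that add atoms: none
Why: Aromatic propargyl Claisen rearrangement ([3,3] shift to a free ortho carbon and enolisation to 5), 1,5-hydrogen shift to an ortho-quinone methide and oxa-6π electrocyclisation should close the pyran ring on the former C4 oxygen only, because the two other phenolic oxygens are MOM-blocked.

Step 4
Reactants: 6 1-[5,7-bis(methoxymethoxy)-2,2-dimethyl-2H-chromen-6-yl]ethanone
Product: 7 1-[5,7-bis(methoxymethoxy)-2,2-dimethyl-3,4-dihydro-2H-chromen-6-yl]ethanone
Conditions: H2 (1 atm), 10% Pd/C, EtOAc, rt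
Reagents that add atoms: none
Why: Catalytic hydrogenation over Pd/C should saturate the styrenic C3=C4 bond of the chromene quickly under neutral conditions that leave the twisted aryl ketone and the MOM acetals alone, and it is done here because no prenyl group is present yet.

Step 5
Reactants: 8 methyl 3-bromo-4-hydroxybenzoate
Product: 9 methyl 3-bromo-4-(methoxymethoxy)benzoate
Conditions: MOMCl (1.3 equiv), K2CO3 (2 equiv), acetone, rt
Reagents that add atoms: chloromethyl methyl ether (MOMCl), COCCl
Why: Williamson-type O-alkylation of the acidic, bromine- and ester-activated phenol should proceed cleanly with a mild carbonate base.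

Step 6
Reactants: 9 methyl 3-bromo-4-(methoxymethoxy)benzoate; 10 4,4,5,5-tetramethyl-2-(3-methylbut-2-en-1-yl)-1,3,2-dioxaborolane (prenylboronic acid pinacol ester)
Product: 11 methyl 4-(methoxymethoxy)-3-(3-methylbut-2-en-1-yl)benzoate
Conditions: 10 (1.5 equiv), Pd(dppf)Cl2 (5 mol %), K3PO4 (3 equiv), THF/H2O 10:1, 65 °C
Reagents that add atoms: none
Why: Suzuki–Miyaura coupling of the aryl bromide with the allylic boronate should deliver the linear prenyl arene when reductive elimination takes place at the unsubstituted allyl terminus, which a wide-bite-angle diphosphine on Pd favours, and the ester and MOM ether are inert to the mild base.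

Step 7
Reactants: 11 methyl 4-(methoxymethoxy)-3-(3-methylbut-2-en-1-yl)benzoate
Product: 12 [4-(methoxymethoxy)-3-(3-methylbut-2-en-1-yl)phenyl]methanol
Conditions: LiAlH4 (1.0 equiv), THF, 0 °C; aqueous NaOH work-up
Reagents that add atoms: none
Why: Hydride reduction of the benzoate with LiAlH4 should give the primary benzylic alcohol without touching the isolated trisubstituted alkene or the MOM acetal.

Step 8
Reactants: 7 1-[5,7-bis(methoxymethoxy)-2,2-dimethyl-3,4-dihydro-2H-chromen-6-yl]ethanone; 12 [4-(methoxymethoxy)-3-(3-methylbut-2-en-1-yl)phenyl]methanol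
Product: 15 1-[5,7-bis(methoxymethoxy)-2,2-dimethyl-3,4-dihydro-2H-chromen-6-yl]-3-[4-(methoxymethoxy)-3-(3-methylbut-2-en-1-yl)phenyl]propan-1-one, via aryl aldehyde 13 (not isolated), via protected chalcone 14 (not isolated)
Conditions: 12 (1.2 equiv), [Cp*IrCl2]2 (2 mol %), KOH (2 equiv), toluene, 85 °C, Ar
Reagents that add atoms: none
Why: Hydrogen-borrowing α-alkylation: the Cp*Ir alkoxide of 12 undergoes β-hydride elimination to aldehyde 13 and an Ir–H, the KOH-generated enolate of 7 condenses with 13 (Claisen–Schmidt) to chalcone 14, and the Ir–H returns the borrowed hydrogen by conjugate reduction of 14 to 15, with water as the only co-product. The closest known reaction type is the Ir- or Ru-catalysed α-alkylation of aryl methyl ketones, including di-ortho-substituted ones, with primary benzylic alcohols. No ring is closed and no stereocentre is formed. The step needs chemoselectivity for the polarised enone C=C over the isolated prenyl C=C and over the ketone C=O, and mono- over dialkylation. The Ir–H is a nucleophilic hydride that does not add to unactivated trisubstituted alkenes, and the OMOM groups on C5 and C7 twist and shield the carbonyl, which should suppress carbonyl reduction, self-aldol and a second condensation at the now hindered α-CH2; the near-stoichiometric amount of 12 supports this. The MOM acetals are inert to KOH.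

Step 9
Reactants: 15 1-[5,7-bis(methoxymethoxy)-2,2-dimethyl-3,4-dihydro-2H-chromen-6-yl]-3-[4-(methoxymethoxy)-3-(3-methylbut-2-en-1-yl)phenyl]propan-1-one
Product: 16 1-(5,7-dihydroxy-2,2-dimethyl-3,4-dihydro-2H-chromen-6-yl)-3-[4-hydroxy-3-(3-methylbut-2-en-1-yl)phenyl]propan-1-one (target)
Conditions: 3 M HCl (aq), MeOH, 40 °C
Reagents that add atoms: none
Why: Acid-catalysed transacetalisation of the three aryl MOM ethers to methanol should free the phenols, and dilute acid at low temperature should neither add to the prenyl C=C, nor cyclise it onto the neighbouring phenol, nor open the chroman ether.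

## Compound list

1 | 2,4,6-trihydroxyacetophenone | CC(=O)c1c(O)cc(O)cc1O | starting material
2 | 3-chloro-3-methylbut-1-yne | CC(C)(Cl)C#C | starting material
3 | 1-[2,6-dihydroxy-4-(2-methylbut-3-yn-2-yloxy)phenyl]ethanone | CC(=O)c1c(O)cc(OC(C)(C)C#C)cc1O | intermediate
4 | 1-[2,6-bis(methoxymethoxy)-4-(2-methylbut-3-yn-2-yloxy)phenyl]ethanone | CC(=O)c1c(OCOC)cc(OC(C)(C)C#C)cc1OCOC | intermediate
5 | 1-[4-hydroxy-2,6-bis(methoxymethoxy)-3-(3-methylbuta-1,2-dien-1-yl)phenyl]ethanone | CC(=O)c1c(OCOC)cc(O)c(C=C=C(C)C)c1OCOC | intermediate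
6 | 1-[5,7-bis(methoxymethoxy)-2,2-dimethyl-2H-chromen-6-yl]ethanone | CC(=O)c1c(OCOC)cc2c(c1OCOC)C=CC(C)(C)O2 | intermediate
7 | 1-[5,7-bis(methoxymethoxy)-2,2-dimethyl-3,4-dihydro-2H-chromen-6-yl]ethanone | CC(=O)c1c(OCOC)cc2c(c1OCOC)CCC(C)(C)O2 | intermediate
8 | methyl 3-bromo-4-hydroxybenzoate | COC(=O)c1ccc(O)c(Br)c1 | starting material
9 | methyl 3-bromo-4-(methoxymethoxy)benzoate | COC(=O)c1ccc(OCOC)c(Br)c1 | intermediate
10 | 4,4,5,5-tetramethyl-2-(3-methylbut-2-en-1-yl)-1,3,2-dioxaborolane | CC(C)=CCB1OC(C)(C)C(C)(C)O1 | starting material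
11 | methyl 4-(methoxymethoxy)-3-(3-methylbut-2-en-1-yl)benzoate | COC(=O)c1ccc(OCOC)c(CC=C(C)C)c1 | intermediate
12 | [4-(methoxymethoxy)-3-(3-methylbut-2-en-1-yl)phenyl]methanol | OCc1ccc(OCOC)c(CC=C(C)C)c1 | intermediate
13 | 4-(methoxymethoxy)-3-(3-methylbut-2-en-1-yl)benzaldehyde | O=Cc1ccc(OCOC)c(CC=C(C)C)c1 | intermediate
14 | (E)-1-[5,7-bis(methoxymethoxy)-2,2-dimethyl-3,4-dihydro-2H-chromen-6-yl]-3-[4-(methoxymethoxy)-3-(3-methylbut-2-en-1-yl)phenyl]prop-2-en-1-one | CC(C)=CCc1cc(/C=C/C(=O)c2c(OCOC)cc3c(c2OCOC)CCC(C)(C)O3)ccc1OCOC | intermediate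
15 | 1-[5,7-bis(methoxymethoxy)-2,2-dimethyl-3,4-dihydro-2H-chromen-6-yl]-3-[4-(methoxymethoxy)-3-(3-methylbut-2-en-1-yl)phenyl]propan-1-one | CC(C)=CCc1cc(CCC(=O)c2c(OCOC)cc3c(c2OCOC)CCC(C)(C)O3)ccc1OCOC | intermediate
16 | 1-(5,7-dihydroxy-2,2-dimethyl-3,4-dihydro-2H-chromen-6-yl)-3-[4-hydroxy-3-(3-methylbut-2-en-1-yl)phenyl]propan-1-one | CC(C)=CCc1cc(CCC(=O)c2c(O)cc3c(c2O)CCC(C)(C)O3)ccc1O | target

## Summary

Total step count: 9 steps.
Longest linear sequence: 6 steps (steps 1, 2, 3, 4, 8, 9).

Three steps most likely to fail:

Step 8 (key step). The catalytic cycle may stall. Condensation of the hindered enolate may be slower than base-induced disproportionation of the liberated aldehyde, or the Ir–H may hand its hydrogen back to the aldehyde faster than to the enone, so that chalcone or starting materials remain. The fallback makes the same bond by a stepwise polar sequence. It sets out from 7 and 12 and comes back at 15. Alcohol 12 is oxidised with MnO2 in CH2Cl2 at rt to the aldehyde 13, now isolated. Claisen–Schmidt condensation of 13 with 7 (KOH, EtOH, rt to 40 °C) should give the chalcone 14, also isolated. Copper hydride conjugate reduction of 14 ([(Ph3P)CuH]6 cat., polymethylhydrosiloxane, toluene, rt, then aqueous fluoride work-up) should reduce only the enone C=C and leave the prenyl group, giving 15. This fallback makes no compound outside the list (F0).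

Step 1. Alkylation may not stop at the C4 oxygen and may go on at the ortho hydroxyls, or it may turn to the ring carbons of the electron-rich phloroglucinol nucleus. The fallback builds the pyran ring by C-prenylation and cycloetherification instead. It sets out from 1 and comes back at 7, bypassing 3 to 6. Friedel–Crafts prenylation of 1 with 2-methylbut-3-en-2-ol and BF3·OEt2 in dioxane at rt should give 1-[2,4,6-trihydroxy-3-(3-methylbut-2-en-1-yl)phenyl]ethanone F1. Acid-catalysed cyclisation (TsOH cat., toluene, 80 °C) should give 1-(5,7-dihydroxy-2,2-dimethyl-3,4-dihydro-2H-chromen-6-yl)ethanone F2, which is separated by chromatography from the isomer closed on an ortho oxygen. Bis-MOM protection of F2 (NaH, MOMCl, DMF) gives 7.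

Step 6. Carbon–carbon bond formation may occur at the substituted terminus of the prenyl–palladium intermediate, giving the 1,1-dimethylallyl isomer, or protodeboronation may outrun transmetalation. The fallback installs the prenyl group by an aromatic Claisen rearrangement, which fixes both its position and its linear form. It sets out from 2 and comes back at 11. Bought methyl 4-hydroxybenzoate F3 is O-alkylated with 2 (K2CO3, KI, CuI, acetone, 55 °C) to methyl 4-(2-methylbut-3-yn-2-yloxy)benzoate F4. Semihydrogenation (H2, lead-poisoned Pd/CaCO3, quinoline, EtOAc) gives methyl 4-(2-methylbut-3-en-2-yloxy)benzoate F5. Heating in N,N-diethylaniline at 130 °C should give methyl 4-hydroxy-3-(3-methylbut-2-en-1-yl)benzoate F6 by [3,3] shift. MOM protection (MOMCl, K2CO3, acetone) gives 11.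

## Further compounds

F0 | step 8 | none | none
F1 | step 1 | 1-[2,4,6-trihydroxy-3-(3-methylbut-2-en-1-yl)phenyl]ethanone | CC(=O)c1c(O)cc(O)c(CC=C(C)C)c1O
F2 | step 1 | 1-(5,7-dihydroxy-2,2-dimethyl-3,4-dihydro-2H-chromen-6-yl)ethanone | CC(=O)c1c(O)cc2c(c1O)CCC(C)(C)O2
F3 | step 6 | methyl 4-hydroxybenzoate | COC(=O)c1ccc(O)cc1
F4 | step 6 | methyl 4-(2-methylbut-3-yn-2-yloxy)benzoate | COC(=O)c1ccc(OC(C)(C)C#C)cc1
F5 | step 6 | methyl 4-(2-methylbut-3-en-2-yloxy)benzoate | COC(=O)c1ccc(OC(C)(C)C=C)cc1
F6 | step 6 | methyl 4-hydroxy-3-(3-methylbut-2-en-1-yl)benzoate | COC(=O)c1ccc(O)c(CC=C(C)C)c1
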